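**Retrosynthetic overview**

- Numbering and the feature the route rests on: cyclobutane C1–C2–C7–C8 (decenyl chain on C1), ring A C2–C3=C4–C5–C6–C7, cyclopentane C6–C7–C8–C9–C10, ring B C5–C6–C10–C11=C12–C13, ester carbon C14 on C13. Cyclobutane plus ring A is the bicyclo[4.2.0]octadiene valence isomer of a trans-7,8-disubstituted cycloocta-1,3,5-triene (ring C1–C8). Ring B plus the cyclopentane is the intramolecular Diels–Alder adduct of a C10–C13 (E,E)-dienoate with the C5=C6 alkene.
- Key disconnections: C6–C10/C5–C13 (retro-Diels–Alder), C2–C7 (retro-6π) and C1–C8 (retro-8π) lead to an (E,Z,Z,E)-tetraene, which is unmasked from a C3≡C4/C5≡C6 diyne. A silyloxy group at C9 is carried as a removable handle for the absolute sense and is deleted at the end.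
- The dienediyne is cut at C6–C7 (Sonogashira). The C1–C6 enediyne with the chain comes from a vinyl iodide and a butadiyne linchpin, with the chain E-alkene set by dissolving-metal reduction. The C7–C14 iodotrienoate gets its C9 carbinol from an asymmetric alkynylation of a muconate semialdehyde ester, not from reduction of a divinyl ketone, whose two alkenyl groups a chiral reductant could not tell apart.
- Ring order, all in one operation: cyclooctatriene (transient), then cyclobutane and ring A together, then cyclopentane and ring B together.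

Key step: step 13

Assumption: in step 8 the (R,R) antipode of the ProPhenol ligand is taken to deliver the alkynyl group to the Re face of the aldehyde, by analogy with its reported alkynylations, giving the (6S) carbinol. The configuration is to be checked on 15 (Mosher esters), and the (S,S) ligand is used if the sense is the reverse.

**Route**

Step 1
Reactants: 1 undec-10-yn-1-ol
Product: 2 undec-9-yn-1-ol
Conditions: KOtBu, DMSO, rt
Reagents that add atoms: none
Why: Base-mediated propargyl–allenyl isomerisation moves the terminal alkyne one position inward to the more stable methyl alkyne, where migration at room temperature should stop.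

Step 2
Reactants: 2 undec-9-yn-1-ol
Product: 3 (9E)-undec-9-en-1-ol
Conditions: Li, NH3 (l), THF, −33 °C; NH4Cl
Reagents that add atoms: none
Why: Dissolving-metal reduction of the isolated internal alkyne passes through the trans vinyl radical anion and should give only the E alkene, which fixes the geometry of the chain terminus.

Step 3
Reactants: 3 (9E)-undec-9-en-1-ol
Product: 4 (9E)-undec-9-enal
Conditions: TEMPO (cat.), PhI(OAc)2, CH2Cl2, rt
Reagents that add atoms: none
Why: Oxoammonium-mediated oxidation of the primary alcohol stops at the aldehyde and leaves the alkene untouched and unisomerised.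

Step 4
Reactants: 4 (9E)-undec-9-enal
Product: 5 (1E,10E)-1-iodododeca-1,10-diene
Conditions: CrCl2, CHI3, dioxane/THF (6:1), 0 °C to rt
Reagents that add atoms: iodoform, IC(I)I
Why: Takai olefination, in which the gem-dichromium species from iodoform adds to the aldehyde and anti-elimination delivers the E vinyl iodide (C1=C2).

Step 5
Reactants: 5 (1E,10E)-1-iodododeca-1,10-diene; 6 1,4-bis(trimethylsilyl)buta-1,3-diyne
Product: 9 trimethyl[(5E,14E)-hexadeca-5,14-diene-1,3-diyn-1-yl]silane, via lithium 4-(trimethylsilyl)buta-1,3-diyn-1-ide 7 (not isolated), via bromo[4-(trimethylsilyl)buta-1,3-diyn-1-yl]zinc 8 (not isolated)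
Conditions: 6, MeLi·LiBr, THF, rt; ZnBr2, 0 °C; then 5, Pd(PPh3)4 (cat.), rt
Reagents that add atoms: none
Why: Mono-desilylation of the bis-silyl diyne by MeLi, transmetalation to zinc and Negishi coupling (oxidative addition of zerovalent palladium into the C–I bond with retention) should give the E enediyne without a copper co-catalyst that could homocouple the diyne.

Step 6
Reactants: 10 (2E)-4,4-dimethoxybut-2-enal; 11 methyl (triphenyl-λ5-phosphanylidene)acetate
Product: 12 methyl (2E,4E)-6,6-dimethoxyhexa-2,4-dienoate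
Conditions: CH2Cl2, rt
Reagents that add atoms: none
Why: Wittig olefination with a stabilised ylide is E-selective and keeps the existing E alkene, giving the (E,E)-dienoate (C10–C14).

Step 7
Reactants: 12 methyl (2E,4E)-6,6-dimethoxyhexa-2,4-dienoate
Product: 13 methyl (2E,4E)-6-oxohexa-2,4-dienoate
Conditions: Amberlyst-15, acetone/H2O, rt
Reagents that add atoms: water, O
Why: Acid-catalysed acetal hydrolysis frees the aldehyde (C9) while the conjugated methyl ester is stable to the mild acid.

Step 8
Reactants: 13 methyl (2E,4E)-6-oxohexa-2,4-dienoate; 14 ethynyltrimethylsilane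
Product: 15 methyl (2E,4E,6S)-6-hydroxy-8-(trimethylsilyl)octa-2,4-dien-7-ynoate
Conditions: (R,R)-ProPhenol (20 mol%), Ph3P=O (40 mol%), Me2Zn, toluene, 4 °C
Reagents that add atoms: none
Why: Zinc–ProPhenol asymmetric alkynylation of an α,β-unsaturated aldehyde, in which the dinuclear zinc complex binds the aldehyde and transfers the alkynyl group to its Re face, sets C9 (C6 of the chain) as S; 1,2-addition is expected and the ester is inert to the alkynylzinc.

Step 9
Reactants: 15 methyl (2E,4E,6S)-6-hydroxy-8-(trimethylsilyl)octa-2,4-dien-7-ynoate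
Product: 16 methyl (2E,4E,6S)-6-[(tert-butyldimethylsilyl)oxy]-8-(trimethylsilyl)octa-2,4-dien-7-ynoate
Conditions: TBSCl, imidazole, DMF, rt
Reagents that add atoms: tert-butyldimethylsilyl chloride, CC(C)(C)[Si](C)(C)Cl
Why: Imidazole-promoted O-silylation of the secondary alcohol under weakly basic conditions leaves the stereocentre and the dienoate untouched.

Step 10
Reactants: 16 methyl (2E,4E,6S)-6-[(tert-butyldimethylsilyl)oxy]-8-(trimethylsilyl)octa-2,4-dien-7-ynoate
Product: 17 methyl (2E,4E,6S)-6-[(tert-butyldimethylsilyl)oxy]octa-2,4-dien-7-ynoate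
Conditions: K2CO3 (cat.), MeOH, 0 °C
Reagents that add atoms: none
Why: Methanolysis cleaves the alkynyl C–Si bond far faster than the secondary O–Si bond, and the methyl ester is degenerate toward methanol.

Step 11
Reactants: 17 methyl (2E,4E,6S)-6-[(tert-butyldimethylsilyl)oxy]octa-2,4-dien-7-ynoate
Product: 19 methyl (2E,4E,6S,7E)-6-[(tert-butyldimethylsilyl)oxy]-8-iodoocta-2,4,7-trienoate, via alkenylzirconocene chloride 18 (not isolated)
Conditions: Cp2Zr(H)Cl, THF, 0 °C to rt; then I2, 0 °C
Reagents that add atoms: iodine, II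
Why: Hydrozirconation adds Zr–H syn across the terminal alkyne with zirconium on the terminal carbon, faster than it attacks the ester, and iodinolysis with retention gives the E vinyl iodide (C7=C8).

Step 12
Reactants: 9 trimethyl[(5E,14E)-hexadeca-5,14-diene-1,3-diyn-1-yl]silane; 19 methyl (2E,4E,6S,7E)-6-[(tert-butyldimethylsilyl)oxy]-8-iodoocta-2,4,7-trienoate
Product: 21 methyl (2E,4E,6S,7E,13E,22E)-6-[(tert-butyldimethylsilyl)oxy]tetracosa-2,4,7,13,22-pentaene-9,11-diynoate, via (5E,14E)-hexadeca-5,14-diene-1,3-diyne 20 (not isolated)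
Conditions: 9, K2CO3, MeOH/THF, 0 °C; then 19, Pd(PPh3)4 (cat.), CuI (cat.), iPr2NH, THF, rt, degassed
Reagents that add atoms: none
Why: Methanolysis frees the terminal diyne, which is coupled at once in a Sonogashira reaction (oxidative addition of zerovalent palladium into the C–I bond with retention of the E geometry, then transmetalation from the copper acetylide); the hindered amine should neither add to the dienoate nor disturb the silyl ether.

Step 13
Reactants: 21 methyl (2E,4E,6S,7E,13E,22E)-6-[(tert-butyldimethylsilyl)oxy]tetracosa-2,4,7,13,22-pentaene-9,11-diynoate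
Product: 25 C9-silyloxy tetracyclic methyl ester (silyloxy group cis to H8), via (E,Z,Z,E)-tetraene 22 (not isolated), via trans-7,8-disubstituted cyclooctatriene 23 (not isolated), via cis-bicyclo[4.2.0]octadiene 24 (not isolated)
Conditions: H2 (1 atm), Pd/CaCO3 poisoned with Pb(OAc)2, quinoline, CH2Cl2, 25 °C; filter; toluene, 110 °C
Reagents that add atoms: none
Why: Syn delivery of hydrogen to both alkynes on lead-poisoned palladium spares the E alkenes and releases tetraene 22, which closes by thermal conrotatory 8π electrocyclisation (C1–C8, substituents trans in 23), disrotatory 6π electrocyclisation (C2–C7, cis-fused cyclobutane/ring A in 24) and an intramolecular Diels–Alder reaction of the C10–C13 dienoate with C5=C6 (C6–C10 and C5–C13), the known thermal cascade of endiandric type. The 6π closure is reversible, so the bicyclic isomer whose C8 arm lies on the ring A face is drained by the cycloaddition while the isomer with the arm on the far face returns through 23. The cycloaddition is a 4+2 closure across the three-atom tether C7–C8–C9: the cyclopentane closes through the tether on the ring A face that carries the cyclobutane, and ring B forms as the new cyclohexene with C11=C12 turned away from ring A, which gives the trans C6–C10 junction, cis H5/H6 (suprafacial on the ring alkene) and cis H10/H13 (E,E diene). The periselectivity needed is that the dienoate acts as the 4π partner toward C5=C6 rather than the ring diene adding to C10=C11; the s-cis dienoate spanning C5=C6 from a five-membered tether ring is the geometrically easier mode. The absolute sense rests on C9: of the two helical series the one drawn carries the bulky silyloxy group on the convex face of the forming cyclopentane, away from C1 and its hydrogen, and should be favoured in the cycloaddition transition state when retro-8π is fast enough to equilibrate the series, and otherwise only by whatever torquoselectivity the allylic centre exerts on the conrotation. Both tetracyclic diastereomers are enantiopure at the core because C9 is, so chromatographic separation should secure the optical purity of 25 whatever the ratio.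

Step 14
Reactants: 25 C9-silyloxy tetracyclic methyl ester
Product: 26 C9-hydroxy tetracyclic methyl ester (hydroxyl cis to H8)
Conditions: HF·pyridine, pyridine, THF, 0 °C to rt
Reagents that add atoms: none
Why: Fluoride-driven Si–O cleavage under buffered, non-basic conditions avoids epimerisation or conjugation of the β,γ-unsaturated ester at C13.

Step 15
Reactants: 26 C9-hydroxy tetracyclic methyl ester
Product: 27 C9 O-phenyl thionocarbonate of the tetracyclic methyl ester
Conditions: PhOC(S)Cl, pyridine, DMAP, CH2Cl2, 0 °C to rt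
Reagents that add atoms: O-phenyl carbonochloridothioate, S=C(Cl)Oc1ccccc1
Why: DMAP-catalysed thioacylation under near-neutral conditions is chosen over an alkoxide-based xanthate formation, because an alkoxide at C9 could epimerise C13 or attack the ester.

Step 16
Reactants: 27 C9 O-phenyl thionocarbonate of the tetracyclic methyl ester
Product: 28 target methyl ester (CNP0133550.1)
Conditions: Bu3SnH (excess, high concentration), Et3B, air, benzene, rt
Reagents that add atoms: none
Why: Barton–McCombie deoxygenation, in which the stannyl radical adds to C=S, β-scission gives the secondary C9 radical and hydrogen transfer from Bu3SnH makes C9 a CH2; low temperature and concentrated stannane are chosen so that hydrogen transfer outruns opening of the adjacent cyclobutane.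

**Compound list**

1 | undec-10-yn-1-ol | C#CCCCCCCCCCO | starting material
2 | undec-9-yn-1-ol | CC#CCCCCCCCCO | intermediate
3 | (9E)-undec-9-en-1-ol | C/C=C/CCCCCCCCO | intermediate
4 | (9E)-undec-9-enal | C/C=C/CCCCCCCC=O | intermediate
5 | (1E,10E)-1-iodododeca-1,10-diene | C/C=C/CCCCCCC/C=C/I | intermediate
6 | 1,4-bis(trimethylsilyl)buta-1,3-diyne | C[Si](C)(C)C#CC#C[Si](C)(C)C | starting material
7 | lithium 4-(trimethylsilyl)buta-1,3-diyn-1-ide (not isolated) | [Li]C#CC#C[Si](C)(C)C | intermediate
8 | bromo[4-(trimethylsilyl)buta-1,3-diyn-1-yl]zinc (not isolated) | Br[Zn]C#CC#C[Si](C)(C)C | intermediate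
9 | trimethyl[(5E,14E)-hexadeca-5,14-diene-1,3-diyn-1-yl]silane | C/C=C/CCCCCCC/C=C/C#CC#C[Si](C)(C)C | intermediate
10 | (2E)-4,4-dimethoxybut-2-enal (fumaraldehyde mono(dimethyl acetal)) | COC(OC)/C=C/C=O | starting material
11 | methyl (triphenyl-λ5-phosphanylidene)acetate | COC(=O)C=P(c1ccccc1)(c1ccccc1)c1ccccc1 | starting material
12 | methyl (2E,4E)-6,6-dimethoxyhexa-2,4-dienoate | COC(OC)/C=C/C=C/C(=O)OC | intermediate
13 | methyl (2E,4E)-6-oxohexa-2,4-dienoate | O=C/C=C/C=C/C(=O)OC | intermediate
14 | ethynyltrimethylsilane | C#C[Si](C)(C)C | starting material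
15 | methyl (2E,4E,6S)-6-hydroxy-8-(trimethylsilyl)octa-2,4-dien-7-ynoate | C[Si](C)(C)C#C[C@@H](O)/C=C/C=C/C(=O)OC | intermediate
16 | methyl (2E,4E,6S)-6-[(tert-butyldimethylsilyl)oxy]-8-(trimethylsilyl)octa-2,4-dien-7-ynoate | C[Si](C)(C)C#C[C@@H](O[Si](C)(C)C(C)(C)C)/C=C/C=C/C(=O)OC | intermediate
17 | methyl (2E,4E,6S)-6-[(tert-butyldimethylsilyl)oxy]octa-2,4-dien-7-ynoate | C#C[C@@H](O[Si](C)(C)C(C)(C)C)/C=C/C=C/C(=O)OC | intermediate
18 | chlorobis(cyclopentadienyl)[(1E,3S,4E,6E)-3-(tert-butyldimethylsilyloxy)-7-methoxycarbonylhepta-1,4,6-trien-1-yl]zirconium (not isolated) | Cl[Zr](/C=C/[C@@H](O[Si](C)(C)C(C)(C)C)/C=C/C=C/C(=O)OC)(C1C=CC=C1)C1C=CC=C1 | intermediate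
19 | methyl (2E,4E,6S,7E)-6-[(tert-butyldimethylsilyl)oxy]-8-iodoocta-2,4,7-trienoate | I/C=C/[C@@H](O[Si](C)(C)C(C)(C)C)/C=C/C=C/C(=O)OC | intermediate
20 | (5E,14E)-hexadeca-5,14-diene-1,3-diyne (not isolated) | C/C=C/CCCCCCC/C=C/C#CC#C | intermediate
21 | methyl (2E,4E,6S,7E,13E,22E)-6-[(tert-butyldimethylsilyl)oxy]tetracosa-2,4,7,13,22-pentaene-9,11-diynoate (C6 of the chain is C9 of the ring numbering) | C/C=C/CCCCCCC/C=C/C#CC#C/C=C/[C@@H](O[Si](C)(C)C(C)(C)C)/C=C/C=C/C(=O)OC | intermediate
22 | methyl (2E,4E,6R,7E,9Z,11Z,13E,22E)-6-[(tert-butyldimethylsilyl)oxy]tetracosa-2,4,7,9,11,13,22-heptaenoate (not isolated; same spatial arrangement at C6 as in 21, the descriptor changes by priority only) | C/C=C/CCCCCCC/C=C/C=C\C=C/C=C/[C@@H](O[Si](C)(C)C(C)(C)C)/C=C/C=C/C(=O)OC | intermediate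
23 | trans-7,8-disubstituted cycloocta-1,3,5-triene (not isolated): ring C1–C8 with Z alkenes C2=C3, C4=C5, C6=C7; (8E)-dec-8-enyl on C1 trans to the C9–C14 silyloxy dienoate arm on C8 | C/C=C/CCCCCCC[C@@H]1/C=C\C=C/C=C\[C@H]1[C@@H](O[Si](C)(C)C(C)(C)C)/C=C/C=C/C(=O)OC | intermediate
24 | cis-fused bicyclo[4.2.0]octa-2,4-diene (not isolated): cyclobutane C1–C2–C7–C8 and cyclohexadiene C2–C3=C4–C5=C6–C7, H2/H7 cis, decenyl on C1 trans to the arm on C8, arm on the cyclohexadiene face | C/C=C/CCCCCCC[C@@H]1[C@H]2C=CC=C[C@H]2[C@H]1[C@@H](O[Si](C)(C)C(C)(C)C)/C=C/C=C/C(=O)OC | intermediate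
25 | tetracyclic silyl ether: CO2Me on C13, (8E)-dec-8-enyl on C1 (cyclobutane face remote from ring A), OTBS on C9 cis to H8 and trans to H10; H2, H5, H6, H7 on one face of ring A; H6/H10 trans; H10/H13 cis | C/C=C/CCCCCCC[C@@H]1[C@H]2C=C[C@@H]3[C@@H]4[C@H]2[C@H]1[C@@H](O[Si](C)(C)C(C)(C)C)[C@H]4C=C[C@H]3C(=O)OC | intermediate
26 | tetracyclic C9 alcohol (as 25, OH in place of OTBS) | C/C=C/CCCCCCC[C@@H]1[C@H]2C=C[C@@H]3[C@@H]4[C@H]2[C@H]1[C@@H](O)[C@H]4C=C[C@H]3C(=O)OC | intermediate
27 | tetracyclic C9 O-phenyl thionocarbonate (as 25, OC(S)OPh in place of OTBS) | C/C=C/CCCCCCC[C@@H]1[C@H]2C=C[C@@H]3[C@@H]4[C@H]2[C@H]1[C@@H](OC(=S)Oc5ccccc5)[C@H]4C=C[C@H]3C(=O)OC | intermediate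
28 | CNP0133550.1: tetracyclic methyl ester with CH2 at C9, (8E)-dec-8-enyl on C1, CO2Me on C13 | C/C=C/CCCCCCC[C@@H]1[C@H]2C=C[C@@H]3[C@@H]4[C@H]2[C@H]1C[C@H]4C=C[C@H]3C(=O)OC | target

**Step count**

Total: 16 steps. Longest linear sequence: 11 steps (10 to 28, steps 6–16); the chain branch (1 to 28) is 10 steps.

**Steps most likely to fail, with fallbacks**

1. Step 13. The C9 centre may discriminate the two conrotatory senses only weakly or in the opposite direction. If retro-8π is slow at the cycloaddition temperature, the ratio is fixed by torquoselectivity alone, and the diastereomer with the enantiomeric core may predominate. Optical purity is not at stake, since each diastereomer is enantiopure and separable, but material is. The fallback moves the control to the other C9 configuration, which mainly helps if the sense is reversed rather than weak; it sets out from aldehyde 13 and rejoins the route at 28. Alkynylation of 13 with 14 under the (S,S)-ProPhenol/Me2Zn conditions should give the (6R) propargylic alcohol F1. TBSCl/imidazole gives its silyl ether F2, and K2CO3/MeOH the terminal alkyne F3. Cp2Zr(H)Cl then I2 leads through the alkenylzirconocene F4 to the (6R) iodotrienoate F5. Sonogashira coupling with diyne 20 gives the (6R) dienediyne F6. Semihydrogenation and heating as in step 13 lead through the tetraene F7, the cyclooctatriene F8 and the bicyclooctadiene F9 to the 9-epimeric tetracycle F10, which has the same core with the silyloxy group cis to H10. HF·pyridine gives the 9-epimeric alcohol F11, PhOC(S)Cl/pyridine/DMAP the 9-epimeric thionocarbonate F12, and Bu3SnH/Et3B then gives 28.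

2. Step 16. The C9 radical is a cyclobutylcarbinyl radical and also homoallylic to C11=C12. Ring opening by cleavage of C8–C1, or a 1,2-vinyl shift, may compete with hydrogen transfer, and stannyl radicals may isomerise the chain alkene. The fallback avoids a free C9 radical; it sets out from alcohol 26 and rejoins at 28. Oxidation with Dess–Martin periodinane (buffered with NaHCO3) gives the C9 ketone F13. Condensation with TsNHNH2 (MeOH, rt) gives the tosylhydrazone F14. Reduction with catecholborane (CHCl3, 0 °C) followed by NaOAc·3H2O (reflux) expels sulfinate and nitrogen from the derived diazene and leaves CH2 at C9. Contact of the β,γ-unsaturated ketone with acid or base must be kept short, because enolisation toward C10 would endanger the trans C6–C10 junction.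

3. Step 8. Background addition of uncomplexed alkynylzinc, or methyl transfer to the electron-poor dienal, may erode the enantiomeric excess, which passes undiminished into 28. The fallback uses stoichiometric reagent control; it sets out from aldehyde 13 and rejoins at 15. Lithium (trimethylsilyl)acetylide (from 14 and n-BuLi, THF, −78 °C) adds to the aldehyde to give the racemic carbinol F15. MnO2 (CH2Cl2, rt) gives the ynone F16. Midland reduction with (S)-Alpine-Borane (B-isopinocampheyl-9-borabicyclo[3.3.1]nonane from (−)-α-pinene, THF, rt), in which the alkynyl group is the small substituent, should give the (6S) alcohol 15.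

Further compounds
F1 | step 13 | methyl (2E,4E,6R)-6-hydroxy-8-(trimethylsilyl)octa-2,4-dien-7-ynoate | C[Si](C)(C)C#C[C@H](O)/C=C/C=C/C(=O)OC
F2 | step 13 | methyl (2E,4E,6R)-6-[(tert-butyldimethylsilyl)oxy]-8-(trimethylsilyl)octa-2,4-dien-7-ynoate | C[Si](C)(C)C#C[C@H](O[Si](C)(C)C(C)(C)C)/C=C/C=C/C(=O)OC
F3 | step 13 | methyl (2E,4E,6R)-6-[(tert-butyldimethylsilyl)oxy]octa-2,4-dien-7-ynoate | C#C[C@H](O[Si](C)(C)C(C)(C)C)/C=C/C=C/C(=O)OC
F4 | step 13 | chlorobis(cyclopentadienyl)[(1E,3R,4E,6E)-3-(tert-butyldimethylsilyloxy)-7-methoxycarbonylhepta-1,4,6-trien-1-yl]zirconium (not isolated) | Cl[Zr](/C=C/[C@H](O[Si](C)(C)C(C)(C)C)/C=C/C=C/C(=O)OC)(C1C=CC=C1)C1C=CC=C1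
F5 | step 13 | methyl (2E,4E,6R,7E)-6-[(tert-butyldimethylsilyl)oxy]-8-iodoocta-2,4,7-trienoate | I/C=C/[C@H](O[Si](C)(C)C(C)(C)C)/C=C/C=C/C(=O)OC
F6 | step 13 | methyl (2E,4E,6R,7E,13E,22E)-6-[(tert-butyldimethylsilyl)oxy]tetracosa-2,4,7,13,22-pentaene-9,11-diynoate | C/C=C/CCCCCCC/C=C/C#CC#C/C=C/[C@H](O[Si](C)(C)C(C)(C)C)/C=C/C=C/C(=O)OC
F7 | step 13 | methyl (2E,4E,6S,7E,9Z,11Z,13E,22E)-6-[(tert-butyldimethylsilyl)oxy]tetracosa-2,4,7,9,11,13,22-heptaenoate (not isolated) | C/C=C/CCCCCCC/C=C/C=C\C=C/C=C/[C@H](O[Si](C)(C)C(C)(C)C)/C=C/C=C/C(=O)OC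
F8 | step 13 | trans-7,8-disubstituted cycloocta-1,3,5-triene of the C9-epimeric series (not isolated) | C/C=C/CCCCCCC[C@@H]1/C=C\C=C/C=C\[C@H]1[C@H](O[Si](C)(C)C(C)(C)C)/C=C/C=C/C(=O)OC
F9 | step 13 | cis-fused bicyclo[4.2.0]octa-2,4-diene of the C9-epimeric series (not isolated) | C/C=C/CCCCCCC[C@@H]1[C@H]2C=CC=C[C@H]2[C@H]1[C@H](O[Si](C)(C)C(C)(C)C)/C=C/C=C/C(=O)OC
F10 | step 13 | 9-epimer of 25 (OTBS on C9 cis to H10) | C/C=C/CCCCCCC[C@@H]1[C@H]2C=C[C@@H]3[C@@H]4[C@H]2[C@H]1[C@H](O[Si](C)(C)C(C)(C)C)[C@H]4C=C[C@H]3C(=O)OC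
F11 | step 13 | 9-epimer of 26 (OH on C9 cis to H10) | C/C=C/CCCCCCC[C@@H]1[C@H]2C=C[C@@H]3[C@@H]4[C@H]2[C@H]1[C@H](O)[C@H]4C=C[C@H]3C(=O)OC
F12 | step 13 | 9-epimer of 27 (O-phenyl thionocarbonate on C9 cis to H10) | C/C=C/CCCCCCC[C@@H]1[C@H]2C=C[C@@H]3[C@@H]4[C@H]2[C@H]1[C@H](OC(=S)Oc5ccccc5)[C@H]4C=C[C@H]3C(=O)OC
F13 | step 16 | tetracyclic C9 ketone | C/C=C/CCCCCCC[C@@H]1[C@H]2C=C[C@@H]3[C@@H]4[C@H]2[C@H]1C(=O)[C@H]4C=C[C@H]3C(=O)OC
F14 | step 16 | tetracyclic C9 ketone 4-methylbenzenesulfonylhydrazone | C/C=C/CCCCCCC[C@@H]1[C@H]2C=C[C@@H]3[C@@H]4[C@H]2[C@H]1C(=NNS(=O)(=O)c5ccc(C)cc5)[C@H]4C=C[C@H]3C(=O)OC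
F15 | step 8 | racemic methyl (2E,4E)-6-hydroxy-8-(trimethylsilyl)octa-2,4-dien-7-ynoate | C[Si](C)(C)C#CC(O)/C=C/C=C/C(=O)OC
F16 | step 8 | methyl (2E,4E)-6-oxo-8-(trimethylsilyl)octa-2,4-dien-7-ynoate | C[Si](C)(C)C#CC(=O)/C=C/C=C/C(=O)OC
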